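The route rests on cutting the O1–C2 bond of the dihydropyran ring, which opens the chroman to an ortho-(E)-phytyl phenol. The key step exploits the tertiary ether carbon C2, which in the open form is a trisubstituted alkene carbon at the end of the six-atom chain O1–C8a–C4a–C4–C3–C2. A confined chiral Brønsted acid protonates the future C3 and the phenolic oxygen closes onto C2, so the pyran ring and the only ring stereocentre form in one operation. The precursor is the phytylated monoacetate of 2,5-dimethylhydroquinone: only the cyclising hydroxyl is free, the remote oxygen (future C6–OH) is masked against oxidation and competing acid binding, and 4'R and 8'R come from natural phytol.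

Key step: step 3

Remark on the chemistry: which antipode of the catalyst leads to 2R cannot be predicted; both are made from (R)- or (S)-BINOL, and the one that delivers oxygen to the Re face of the methyl-bearing alkene carbon is to be chosen in a trial run.

Step 1
Reactants: 1 2,5-dimethylhydroquinone (2,5-dimethylbenzene-1,4-diol)
Product: 2 4-hydroxy-2,5-dimethylphenyl acetate
Conditions: Ac2O (1 equiv, added slowly to 3 equiv of 1), pyridine, THF, 0 °C, argon; excess 1 recovered
Reagents that add atoms: acetic anhydride, CC(=O)OC(C)=O
Why: O-acylation of a phenol with an anhydride; 1 is symmetric, so only one monoacetate can form, and the excess of 1 should keep the diacetate minor.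

Step 2
Reactants: 2 4-hydroxy-2,5-dimethylphenyl acetate; 3 natural phytol, (2E,7R,11R)-3,7,11,15-tetramethylhexadec-2-en-1-ol
Product: 4 4-hydroxy-2,5-dimethyl-3-[(2E,7R,11R)-3,7,11,15-tetramethylhexadec-2-en-1-yl]phenyl acetate
Conditions: 2 (1.5 equiv), BF3·OEt2 (0.5 equiv), dioxane, 20 °C, argon; NaHCO3 quench; AgNO3-impregnated SiO2 chromatography to remove the Z isomer
Reagents that add atoms: none
Why: Friedel–Crafts allylation of a phenol by the phytyl cation, which should attack through its primary terminus at the one ring position ortho to the free hydroxyl (the other open position lies ortho to the deactivating acetoxy group) and largely keep the E alkene, while dioxane tempers the acid enough to stop before ring closure and the chain centres are not involved.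

Step 3
Reactants: 4 4-hydroxy-2,5-dimethyl-3-[(2E,7R,11R)-3,7,11,15-tetramethylhexadec-2-en-1-yl]phenyl acetate
Product: 5 (2R,4'R,8'R)-β-tocopheryl acetate, (2R)-2,5,8-trimethyl-2-[(4R,8R)-4,8,12-trimethyltridecyl]-3,4-dihydro-2H-chromen-6-yl acetate
Conditions: IDPi (5 mol %; (S,S)- or (R,R)-imidodiphosphorimidate built from two 3,3'-bis[3,5-bis(trifluoromethyl)phenyl]-BINOL units, each phosphorus carrying a P=N–SO2CF3 group), cyclohexane, 25–40 °C, argon; Et3N quench
Reagents that add atoms: none
Why: Proposed new method: the acid hydrogen-bonds to the single free phenol and passes its proton to the side-chain CH carbon (future C3), so that positive charge grows on the methyl-bearing carbon (future C2) inside the chiral anion while the phenolic oxygen bonds to that carbon in one asynchronous event that returns the proton to the catalyst; the closest known reaction type is the imidodiphosphorimidate-catalysed intramolecular hydroalkoxylation of unactivated alkenes by aliphatic alcohols to 2,2-disubstituted cyclic ethers, extended here to a phenol and a trisubstituted alkene. The pyran ring closes 6-endo-trig, the 5-exo alternative being excluded because it would need the secondary cation. The new stereocentre C2 is controlled by the catalyst pocket alone, which has to deliver oxygen to the Re face of the methyl-bearing alkene carbon, since 4'R and 8'R are too far away to bias the closure. The step needs Markovnikov regioselectivity, secured by the trisubstituted alkene, and enantioface selectivity, for which the substrate offers a geometrically pure E alkene, one hydrogen-bond donor only, and an ortho methyl group that restricts the conformation of the phenol. The product ether is less basic than the alkene and the acetate lowers the electron density of the arene, so product inhibition, ring C-alkylation and re-ionisation at C2 should not compete at these temperatures.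

Step 4
Reactants: 5 (2R,4'R,8'R)-β-tocopheryl acetate
Product: 6 (2R,4'R,8'R)-β-tocopherol, (2R)-2,5,8-trimethyl-2-[(4R,8R)-4,8,12-trimethyltridecyl]-3,4-dihydro-2H-chromen-6-ol
Conditions: K2CO3 (0.3 equiv), degassed MeOH–THF, 20 °C, argon; aq. NH4Cl; SiO2 chromatography under argon
Reagents that add atoms: none
Why: Base-catalysed transesterification of an aryl acetate with methanol (Zemplén-type deacetylation), which touches neither the aryl alkyl ether nor any of the three stereocentres.

Compound list
1 | 2,5-dimethylhydroquinone (2,5-dimethylbenzene-1,4-diol) | Cc1cc(O)c(C)cc1O | starting material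
2 | 4-hydroxy-2,5-dimethylphenyl acetate | CC(=O)Oc1cc(C)c(O)cc1C | intermediate
3 | natural phytol, (2E,7R,11R)-3,7,11,15-tetramethylhexadec-2-en-1-ol | OC/C=C(\C)CCC[C@H](C)CCC[C@H](C)CCCC(C)C | starting material
4 | 4-hydroxy-2,5-dimethyl-3-[(2E,7R,11R)-3,7,11,15-tetramethylhexadec-2-en-1-yl]phenyl acetate | Cc1cc(OC(C)=O)c(C)c(C/C=C(\C)CCC[C@H](C)CCC[C@H](C)CCCC(C)C)c1O | intermediate
5 | (2R,4'R,8'R)-β-tocopheryl acetate, (2R)-2,5,8-trimethyl-2-[(4R,8R)-4,8,12-trimethyltridecyl]-3,4-dihydro-2H-chromen-6-yl acetate | Cc1cc(OC(C)=O)c(C)c2c1O[C@](C)(CCC[C@H](C)CCC[C@H](C)CCCC(C)C)CC2 | intermediate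
6 | (2R,4'R,8'R)-β-tocopherol, (2R)-2,5,8-trimethyl-2-[(4R,8R)-4,8,12-trimethyltridecyl]-3,4-dihydro-2H-chromen-6-ol | Cc1cc(O)c(C)c2c1O[C@](C)(CCC[C@H](C)CCC[C@H](C)CCCC(C)C)CC2 | target

Total step count: 4
Longest linear sequence: 4 steps (1 → 2 → 4 → 5 → 6)

Steps most likely to fail

First, step 3. The process at risk is enantioface discrimination: the flexible chain may not be held in the catalyst pocket, or a loose tertiary cation may close without control by the anion, so that both configurations at C2 form. Acid-induced E/Z equilibration of the alkene before closure would have the same effect. The fallback uses known chemistry, sets out from 4 and comes back at 5. Asymmetric induction is given up and 4 is cyclised with an achiral acid (p-TsOH·H2O cat., toluene, 60 °C), the classical acid-mediated chroman closure of ortho-prenylphenols. This should give 5 together with its C2 epimer (2S,4'R,8'R)-β-tocopheryl acetate F1. The two are diastereomers that differ only at C2 and are separated by preparative HPLC on a polysaccharide carbamate chiral phase, an established separation for 2-epimeric tocopheryl esters. Pure 5 then enters step 4.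

Second, step 2. The processes at risk are loss of alkene geometry in the allyl cation, premature acid-induced ring closure to a chroman without stereocontrol, and O- or poly-alkylation. The fallback replaces the cationic alkylation by an SN2 coupling under basic conditions; it sets out from 1 and 3 and comes back at 4.
- 1 is protected with MOMCl and iPr2NEt in CH2Cl2 to give 1,4-bis(methoxymethoxy)-2,5-dimethylbenzene F2.
- 3 is converted with PBr3 in Et2O at −10 °C into (2E,7R,11R)-phytyl bromide F3.
- F2 is lithiated ortho to a MOM ether (n-BuLi, TMEDA, THF, 0 °C) to give [2,5-bis(methoxymethoxy)-3,6-dimethylphenyl]lithium F4.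
- F4 is coupled with F3 in the presence of CuBr·SMe2 (10 mol %) at −78 to 0 °C. Attack at the primary carbon keeps the E geometry and should give 1,4-bis(methoxymethoxy)-2,5-dimethyl-3-[(2E,7R,11R)-3,7,11,15-tetramethylhexadec-2-en-1-yl]benzene F5.
- HCl in MeOH at 20 °C removes both acetals without protonating the alkene and should give 2,5-dimethyl-3-[(2E,7R,11R)-3,7,11,15-tetramethylhexadec-2-en-1-yl]benzene-1,4-diol F6, which is handled under argon.
- Ac2O (1 equiv) and pyridine in CH2Cl2 at −20 °C acetylate the hydroxyl that has one ortho substituent in preference to the one that has two, which leads to 4.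

Third, step 1. The process at risk is over-acylation: both hydroxyls are equivalent and the first acetate barely slows the second, so diacetate forms alongside and the oxidation-prone diol has to be recycled. The fallback differentiates the oxygens by deprotection instead; it sets out from 1 and comes back at 2. Exhaustive acetylation (Ac2O in excess, pyridine, DMAP cat.) gives 2,5-dimethyl-1,4-phenylene diacetate F7. One equivalent of LiOH in degassed THF–H2O at 0 °C then removes one acetate. The phenoxide of 2 formed in the first hydrolysis is anionic and carries a poorer leaving group, so the second hydrolysis should be slower, and acidification gives 2.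

Further compounds
F1 | step 3 | (2S,4'R,8'R)-β-tocopheryl acetate, (2S)-2,5,8-trimethyl-2-[(4R,8R)-4,8,12-trimethyltridecyl]-3,4-dihydro-2H-chromen-6-yl acetate | Cc1cc(OC(C)=O)c(C)c2c1O[C@@](C)(CCC[C@H](C)CCC[C@H](C)CCCC(C)C)CC2
F2 | step 2 | 1,4-bis(methoxymethoxy)-2,5-dimethylbenzene | COCOc1cc(C)c(OCOC)cc1C
F3 | step 2 | (2E,7R,11R)-phytyl bromide, (2E,7R,11R)-1-bromo-3,7,11,15-tetramethylhexadec-2-ene | BrC/C=C(\C)CCC[C@H](C)CCC[C@H](C)CCCC(C)C
F4 | step 2 | [2,5-bis(methoxymethoxy)-3,6-dimethylphenyl]lithium | [Li]c1c(OCOC)c(C)cc(OCOC)c1C
F5 | step 2 | 1,4-bis(methoxymethoxy)-2,5-dimethyl-3-[(2E,7R,11R)-3,7,11,15-tetramethylhexadec-2-en-1-yl]benzene | COCOc1c(C/C=C(\C)CCC[C@H](C)CCC[C@H](C)CCCC(C)C)c(C)c(OCOC)cc1C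
F6 | step 2 | 2,5-dimethyl-3-[(2E,7R,11R)-3,7,11,15-tetramethylhexadec-2-en-1-yl]benzene-1,4-diol | Cc1cc(O)c(C)c(C/C=C(\C)CCC[C@H](C)CCC[C@H](C)CCCC(C)C)c1O
F7 | step 1 | 2,5-dimethyl-1,4-phenylene diacetate | CC(=O)Oc1cc(C)c(OC(C)=O)cc1C
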